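The rate constants belong to no real substance; the flask was simulated.

I read these flasks at 10 h, so my question was how much coupling the catalyst could get through by then.

    substrate + free catalyst ⇌ catalyst intermediate A (K1 = 140 /M, k1 = 5530 /M/min, Ea1 = 45.0 kJ/mol, ΔH1 = −25.0 kJ/mol)
    catalyst intermediate A ⇌ catalyst intermediate B (K2 = 3.9, k2 = 366 /min, Ea2 = 58.0 kJ/mol, ΔH2 = −26.0 kJ/mol)
    coupling partner + catalyst intermediate B ⇌ catalyst intermediate C (K3 = 140 /M, k3 = 174 /M/min, Ea3 = 58.0 kJ/mol, ΔH3 = −11.0 kJ/mol)
    catalyst intermediate C ⇌ free catalyst + target (K4 = 0.0315 M, k4 = 38.1 /min, Ea4 = 77.0 kJ/mol, ΔH4 = 40.0 kJ/mol)
    coupling partner + protic impurity → quenched reagent (k5 = 11.1 /M/min, Ea5 = 47.0 kJ/mol)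
    substrate + target → side product (k6 = 0.0298 /M/min, Ea6 = 63.0 kJ/mol)
    catalyst intermediate C + catalyst intermediate C ⇌ resting dimer (K7 = 1.21 × 10⁶ /M, k7 = 165 /M/min, Ea7 = 47.0 kJ/mol, ΔH7 = −34.0 kJ/mol)
    (constants at 20 °C)

the same everywhere: substrate 20 mM; coupling partner 12.0 mM; protic impurity 2.00 mM; free catalyst 100 µM; time 10 h
- Thursday's: temperature −20 °C
- Saturday's: temperature 0 °C
- Wednesday's: temperature 20 °C
- Friday's: temperature 40 °C

- the flask that comes out highest in amount of target, in percent of the substrate charged, or "all alike" when all lie within 1.5 percentage points (Thursday's / Saturday's / Wednesday's / Friday's / all alike)
- target at the end, in percent of the substrate charged, Thursday's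
- target at the end, in percent of the substrate charged, Saturday's
- target at the end, in percent of the substrate charged, Wednesday's
- target at the end, in percent of the substrate charged, Friday's

- percent here means substrate units held: one side product or resting dimer counts as two
- a step written with two of one species runs at k times the square of its concentration and takes two of it each time
- all constants are for 20 °C and move with temperature by the activation energies and enthalpies

**The ceiling.** The protic impurity takes coupling partner one for one. In Thursday's flask its half-life at the charged partner was 1.83 h, shorter than the run, so I wrote its whole charge off against the partner. That left u = 10.0 mM, less than the substrate, which made the partner the limiting reagent and put the ceiling at 50.0% of the substrate.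

**Counting rounds.** In Wednesday's flask, at the charges, partner adding to catalyst intermediate B ran at 2.09 /min per catalyst, slower than substrate binding at 111 /min or target release at 38.1 /min. So I took B as the resting state and that addition, with rate constant k, as the rate-limiting step. Each round costs one partner, so, letting the steps run one way as an estimate, I took the partner to fall in pseudo-first-order fashion. I counted the turnover count τ, the rounds a catalyst can make at the charged partner divided by the rounds that charge holds, which equals k times catalyst charge times time: 0.243 for Thursday's, 1.83 for Saturday's, 10.4 for Wednesday's and 47.7 for Friday's. On that one-way estimate, which ignores the cycle running back and which I aimed at the cold flasks but also applied to Wednesday's and Friday's, the share of u used is one minus exp(−τ).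

**Target lost.** Target also meets substrate. I charged it a second count σ, the side step's constant times the substrate beyond the ceiling times the time: 0.00301, 0.0269, 0.179 and 0.932 in the same order. Multiplying the ceiling by both factors gave 10.8%, 40.8%, 41.8% and 19.7%.

**The weak link.** I had put the whole catalyst at B, but some waits as A and some as C. From the equilibrium of the A-to-B step and the ratio of addition to release, B's share came to 80.9% in Thursday's flask and 82.3% in Saturday's. Scaling τ by those shares lowered my numbers to 8.90% and 37.9%. I committed to these, with Wednesday's highest at 41.8%.

**The forecast.** The forecast gave 9%, 38%, 41% and 24% and named Wednesday's, holding of the warm flasks that “the yield is set by the slow substrate + target side reaction eating product”. We differed most on Friday's flask, where my 19.7% stood lower than its figure.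

**The flasks.** They gave 9.00%, 37.1%, 41.0% and 23.4%, with Wednesday's highest, so the forecast held. In Wednesday's flask at 0.889 h, the forward addition alone gave the coupling partner a half-life of 0.95 h, far shorter than the run, a reading worth a count of 7.30, but at the end the partner stood at 3.25% of its charge, more than the 0.0698% that one-way count reckons, beside 14.1% of side product. Thursday's flask at 100 h has a count of 1.97, which on the ceiling reckons 43.0%, and the target there stood at 41.4%.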